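**Assumption:** the target is read as (1R,2S,5R,9S)-2-hydroxy-9-[(3Z)-5-hydroxy-3-methylpent-3-en-1-yl]-1-[(3Z)-5-hydroxy-4-methylpent-3-en-1-yl]-5-methyl-6,8-dioxabicyclo[3.2.2]nonan-7-one, and core locants below follow this name. TBS = tert-butyldimethylsilyl; "TBSO-pentenyl" = (3Z)-5-[(TBS)oxy]-3-methylpent-3-en-1-yl.

## Retrosynthetic overview

1. Target ⇐ tris-TBS ether 23 ⇐ C1-vinyl bicycle 17 + (Z)-vinyl iodide 21 (hydroboration / B-alkyl Suzuki builds the C1 side chain).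
2. 17 ⇐ tertiary vinyldiazoacetate 15 of a 2-silyloxy-oxane: carbenoid → bridged oxonium ylide → [1,2]-shift of the acetal carbon. C1–O8 and C1–C2 form in one operation, so the dioxanone and the oxepane/ε-lactone rings appear together while the oxane is consumed.
3. 15 ⇐ acetoacetate 12 ⇐ pyranone 9 (MeLi addition/diketene, ring-alkene hydrogenation) ⇐ Achmatowicz rearrangement with Sharpless kinetic resolution of furyl carbinol 7.
4. 7 ⇐ furan + aldehyde 4 ⇐ nerol (supplies the C9 side chain with its Z alkene); 21 ⇐ propargyl alcohol.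
5. Ring order: pyranone/oxane ring first (steps 4–7), then dioxanone and oxepane (ε-lactone) simultaneously in step 11.

## Route

**Step 1**
Reactants: 1 nerol
Product: 2 neryl TBS ether
Conditions: TBSCl, imidazole, CH2Cl2, 0 °C → rt
Reagents that add atoms: tert-butyldimethylsilyl chloride, CC(C)(C)[Si](C)(C)Cl
Why: Standard imidazole-promoted silylation of the primary allylic alcohol; no stereocentre is formed and the Z alkene is untouched.

**Step 2**
Reactants: 2 neryl TBS ether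
Product: 4 (4Z)-6-(TBSO)-4-methylhex-4-enal, via secondary ozonide 3 (not isolated)
Conditions: O3 (1 equiv, Sudan Red 7B end-point), CH2Cl2, −78 °C; then Me2S, −78 °C → rt
Reagents that add atoms: ozone, [O-][O+]=O
Why: Chemoselective ozonolysis with reductive work-up, because the isopropylidene alkene is more electron-rich than the alkene deactivated by the allylic silyloxy group; no stereocentre is formed.

**Step 3**
Reactants: 4 (4Z)-6-(TBSO)-4-methylhex-4-enal; 5 furan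
Product: 7 rac-(4Z)-6-(TBSO)-1-(furan-2-yl)-4-methylhex-4-en-1-ol, via 2-furyllithium 6 (not isolated)
Conditions: 5, n-BuLi, THF, 0 °C; then 4, −78 °C; H2O
Reagents that add atoms: none
Why: α-Lithiation of furan and 1,2-addition of the organolithium to the aldehyde give the racemic furyl carbinol.

**Step 4**
Reactants: 7 rac-(4Z)-6-(TBSO)-1-(furan-2-yl)-4-methylhex-4-en-1-ol
Product: 8 (2S)-6-hydroxy-2-(TBSO-pentenyl)-2H-pyran-3(6H)-one (both anomers)
Conditions: Ti(OiPr)4, L-(+)-DIPT, t-BuOOH (0.5 equiv), 4 Å MS, CH2Cl2, −20 °C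
Reagents that add atoms: tert-butyl hydroperoxide, CC(C)(C)OO
Why: Sharpless kinetic resolution coupled to Achmatowicz rearrangement: the L-(+)-tartrate reagent oxidises only the (S)-carbinol (furyl ranks like vinyl in the allylic-alcohol mnemonic), which rearranges with retention to set C9 of the target, and the untouched (R)-7 is removed by chromatography.

**Step 5**
Reactants: 8 (2S)-6-hydroxy-2-(TBSO-pentenyl)-2H-pyran-3(6H)-one
Product: 9 (2S,6S)-6-(TBSO)-2-(TBSO-pentenyl)-2H-pyran-3(6H)-one (2,6-trans)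
Conditions: TBSCl, imidazole, CH2Cl2, 0 °C
Reagents that add atoms: tert-butyldimethylsilyl chloride, CC(C)(C)[Si](C)(C)Cl
Why: Lactol silylation, in which the anomeric effect favours the pseudo-axial silyloxy group trans to the C2 chain; the minor cis anomer is separated.

**Step 6**
Reactants: 9 (2S,6S)-6-(TBSO)-2-(TBSO-pentenyl)-2H-pyran-3(6H)-one
Product: 11 (2S,3R,6S)-6-(TBSO)-2-(TBSO-pentenyl)-3-methyl-3,6-dihydro-2H-pyran-3-yl 3-oxobutanoate, via lithium alkoxide 10 (not isolated)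
Conditions: MeLi, THF, −78 °C; then diketene, −78 → 0 °C; H2O
Reagents that add atoms: methyllithium, [Li]C; diketene, C=C1CC(=O)O1
Why: 1,2-Addition of MeLi to the enone anti to the pseudo-axial anomeric silyloxy group (the facial sense of Luche reductions of these pyranones) sets the tertiary centre (target C5) with oxygen trans to the C2 chain, and the alkoxide is acetoacetylated in situ by diketene.

**Step 7**
Reactants: 11 (2S,3R,6S)-6-(TBSO)-2-(TBSO-pentenyl)-3-methyl-3,6-dihydro-2H-pyran-3-yl 3-oxobutanoate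
Product: 12 (2S,3R,6S)-6-(TBSO)-2-(TBSO-pentenyl)-3-methyloxan-3-yl 3-oxobutanoate
Conditions: H2 (1 atm), RhCl(PPh3)3 (10 mol %), benzene, rt
Reagents that add atoms: none
Why: Wilkinson hydrogenation reduces the cis-disubstituted ring alkene and leaves the trisubstituted side-chain alkene alone; no stereocentre is formed.

**Step 8**
Reactants: 12 (2S,3R,6S)-6-(TBSO)-2-(TBSO-pentenyl)-3-methyloxan-3-yl 3-oxobutanoate
Product: 13 (2S,3R,6S)-6-(TBSO)-2-(TBSO-pentenyl)-3-methyloxan-3-yl 2-diazo-3-oxobutanoate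
Conditions: p-ABSA, Et3N, MeCN, rt
Reagents that add atoms: 4-acetamidobenzenesulfonyl azide, CC(=O)Nc1ccc(cc1)S(=O)(=O)N=[N+]=[N-]
Why: Regitz diazo transfer to the active methylene of the β-keto ester; the stereocentres are not involved.

**Step 9**
Reactants: 13 (2S,3R,6S)-6-(TBSO)-2-(TBSO-pentenyl)-3-methyloxan-3-yl 2-diazo-3-oxobutanoate
Product: 14 (2S,3R,6S)-6-(TBSO)-2-(TBSO-pentenyl)-3-methyloxan-3-yl 2-diazo-3-hydroxybutanoate (carbinol epimers)
Conditions: NaBH4, MeOH, 0 °C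
Reagents that add atoms: none
Why: Borohydride reduction of the ketone of a 2-diazo-3-oxo ester (first half of the Davies vinyldiazoacetate sequence); the new carbinol centre is removed in the next step.

**Step 10**
Reactants: 14 (2S,3R,6S)-6-(TBSO)-2-(TBSO-pentenyl)-3-methyloxan-3-yl 2-diazo-3-hydroxybutanoate
Product: 15 (2S,3R,6S)-6-(TBSO)-2-(TBSO-pentenyl)-3-methyloxan-3-yl 2-diazobut-3-enoate
Conditions: POCl3, Et3N, CH2Cl2, 0 °C (used at once)
Reagents that add atoms: none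
Why: Dehydration of the β-hydroxy diazo ester via its dichlorophosphate gives the vinyldiazoacetate, a donor/acceptor carbenoid precursor with no β-hydride shift available.

**Step 11 (key step)**
Reactants: 15 (2S,3R,6S)-6-(TBSO)-2-(TBSO-pentenyl)-3-methyloxan-3-yl 2-diazobut-3-enoate
Product: 17 (1R,2S,5R,9S)-2-(TBSO)-9-(TBSO-pentenyl)-1-ethenyl-5-methyl-6,8-dioxabicyclo[3.2.2]nonan-7-one, via bridged oxonium ylide 16 (not isolated)
Conditions: Cu(hfacac)2 (10 mol %), CH2Cl2, 40 °C, slow addition (high dilution)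
Reagents that add atoms: none
Why: Proposed new method: the copper vinylcarbenoid is captured by the oxane ring oxygen, which lies 1,3-diaxial to the ester oxygen in the ring-flipped chair, and the resulting oxonium ylide undergoes a Stevens [1,2]-shift of the acetal carbon (O8 → C1), closing the dioxanone and expanding the oxane to the oxepane/ε-lactone; C1 is fixed by the tether to C5 and C2 forms with retention from the 2,6-trans acetal; the closest known reaction is the Cu(hfacac)2-catalysed [1,2]-shift of oxonium ylides from cyclic acetals to give oxygen-bridged rings.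

**Step 12**
Reactants: 18 propargyl alcohol
Product: 20 (2Z)-3-iodo-2-methylprop-2-en-1-ol, via vinylmagnesium chelate 19 (not isolated)
Conditions: MeMgBr, CuI (10 mol %), THF, −10 °C → rt; then I2, −10 °C; H2O
Reagents that add atoms: methylmagnesium bromide, C[Mg]Br; iodine, II
Why: Copper-catalysed anti-carbomagnesiation of the propargylic alkoxide (Duboudin) holds Mg cis to CH2O by chelation, and iodinolysis with retention gives the Z iodide.

**Step 13**
Reactants: 20 (2Z)-3-iodo-2-methylprop-2-en-1-ol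
Product: 21 tert-butyl{[(2Z)-3-iodo-2-methylprop-2-en-1-yl]oxy}dimethylsilane
Conditions: TBSCl, imidazole, CH2Cl2, rt
Reagents that add atoms: tert-butyldimethylsilyl chloride, CC(C)(C)[Si](C)(C)Cl
Why: Standard silylation of the primary allylic alcohol; alkene geometry is unchanged.

**Step 14**
Reactants: 17 (1R,2S,5R,9S)-2-(TBSO)-9-(TBSO-pentenyl)-1-ethenyl-5-methyl-6,8-dioxabicyclo[3.2.2]nonan-7-one; 21 tert-butyl{[(2Z)-3-iodo-2-methylprop-2-en-1-yl]oxy}dimethylsilane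
Product: 23 tris-TBS ether of the target, via B-alkyl-9-BBN 22 (not isolated)
Conditions: 9-BBN, THF, rt; then 21, Pd(dppf)Cl2, AsPh3, Cs2CO3, DMF/H2O, rt
Reagents that add atoms: none
Why: 9-BBN hydroborates only the monosubstituted vinyl group at its terminus, and B-alkyl Suzuki–Miyaura coupling joins it to the vinyl iodide with retention of the Z geometry; the ring stereocentres are untouched.

**Step 15**
Reactants: 23 tris-TBS ether of the target
Product: 24 CNP0105745.1 (target)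
Conditions: HF·pyridine, pyridine, THF, 0 °C → rt
Reagents that add atoms: none
Why: Global desilylation under mildly acidic fluoride conditions, which avoids retro-aldol cleavage or opening of the β-hydroxy lactone; no stereocentre is affected.

## Compound list

1 | nerol, (2Z)-3,7-dimethylocta-2,6-dien-1-ol | CC(C)=CCC/C(C)=C\CO | starting material
2 | neryl TBS ether, tert-butyl{[(2Z)-3,7-dimethylocta-2,6-dien-1-yl]oxy}dimethylsilane | CC(C)=CCC/C(C)=C\CO[Si](C)(C)C(C)(C)C | intermediate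
3 | secondary ozonide, 3,3-dimethyl-5-(TBSO-pentenyl)-1,2,4-trioxolane | CC1(C)OOC(CC/C(C)=C\CO[Si](C)(C)C(C)(C)C)O1 | intermediate
4 | (4Z)-6-[(TBS)oxy]-4-methylhex-4-enal | O=CCC/C(C)=C\CO[Si](C)(C)C(C)(C)C | intermediate
5 | furan | c1ccoc1 | starting material
6 | 2-furyllithium | [Li]c1ccco1 | intermediate
7 | rac-(4Z)-6-[(TBS)oxy]-1-(furan-2-yl)-4-methylhex-4-en-1-ol | OC(CC/C(C)=C\CO[Si](C)(C)C(C)(C)C)c1ccco1 | intermediate
8 | (2S)-6-hydroxy-2-(TBSO-pentenyl)-2H-pyran-3(6H)-one, anomer mixture | O=C1C=CC(O)O[C@H]1CC/C(C)=C\CO[Si](C)(C)C(C)(C)C | intermediate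
9 | (2S,6S)-6-[(TBS)oxy]-2-(TBSO-pentenyl)-2H-pyran-3(6H)-one, 2,6-trans | O=C1C=C[C@H](O[Si](C)(C)C(C)(C)C)O[C@H]1CC/C(C)=C\CO[Si](C)(C)C(C)(C)C | intermediate
10 | lithium (2S,3R,6S)-6-[(TBS)oxy]-2-(TBSO-pentenyl)-3-methyl-3,6-dihydro-2H-pyran-3-olate | C[C@@]1(O[Li])C=C[C@H](O[Si](C)(C)C(C)(C)C)O[C@H]1CC/C(C)=C\CO[Si](C)(C)C(C)(C)C | intermediate
11 | (2S,3R,6S)-6-[(TBS)oxy]-2-(TBSO-pentenyl)-3-methyl-3,6-dihydro-2H-pyran-3-yl 3-oxobutanoate | C[C@@]1(OC(=O)CC(C)=O)C=C[C@H](O[Si](C)(C)C(C)(C)C)O[C@H]1CC/C(C)=C\CO[Si](C)(C)C(C)(C)C | intermediate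
12 | (2S,3R,6S)-6-[(TBS)oxy]-2-(TBSO-pentenyl)-3-methyloxan-3-yl 3-oxobutanoate | C[C@@]1(OC(=O)CC(C)=O)CC[C@H](O[Si](C)(C)C(C)(C)C)O[C@H]1CC/C(C)=C\CO[Si](C)(C)C(C)(C)C | intermediate
13 | (2S,3R,6S)-6-[(TBS)oxy]-2-(TBSO-pentenyl)-3-methyloxan-3-yl 2-diazo-3-oxobutanoate | C[C@@]1(OC(=O)C(=[N+]=[N-])C(C)=O)CC[C@H](O[Si](C)(C)C(C)(C)C)O[C@H]1CC/C(C)=C\CO[Si](C)(C)C(C)(C)C | intermediate
14 | (2S,3R,6S)-6-[(TBS)oxy]-2-(TBSO-pentenyl)-3-methyloxan-3-yl 2-diazo-3-hydroxybutanoate | C[C@@]1(OC(=O)C(=[N+]=[N-])C(C)O)CC[C@H](O[Si](C)(C)C(C)(C)C)O[C@H]1CC/C(C)=C\CO[Si](C)(C)C(C)(C)C | intermediate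
15 | (2S,3R,6S)-6-[(TBS)oxy]-2-(TBSO-pentenyl)-3-methyloxan-3-yl 2-diazobut-3-enoate | C[C@@]1(OC(=O)C(=[N+]=[N-])C=C)CC[C@H](O[Si](C)(C)C(C)(C)C)O[C@H]1CC/C(C)=C\CO[Si](C)(C)C(C)(C)C | intermediate
16 | bridged bicyclic oxonium ylide (ring O bonded to C9, to the acetal carbon and to the ylide carbon) | C[C@]12CC[C@H](O[Si](C)(C)C(C)(C)C)[O+]([C-](C=C)C(=O)O1)[C@H]2CC/C(C)=C\CO[Si](C)(C)C(C)(C)C | intermediate
17 | (1R,2S,5R,9S)-2-[(TBS)oxy]-9-(TBSO-pentenyl)-1-ethenyl-5-methyl-6,8-dioxabicyclo[3.2.2]nonan-7-one | C=C[C@@]12O[C@@H](CC/C(C)=C\CO[Si](C)(C)C(C)(C)C)[C@@](C)(CC[C@@H]1O[Si](C)(C)C(C)(C)C)OC2=O | intermediate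
18 | propargyl alcohol, prop-2-yn-1-ol | C#CCO | starting material
19 | (Z)-3-(bromomagnesio)-2-methylprop-2-en-1-olate, bromomagnesium chelate | C/C(=C/[Mg]Br)CO[Mg]Br | intermediate
20 | (2Z)-3-iodo-2-methylprop-2-en-1-ol | C/C(=C/I)CO | intermediate
21 | tert-butyl{[(2Z)-3-iodo-2-methylprop-2-en-1-yl]oxy}dimethylsilane | C/C(=C/I)CO[Si](C)(C)C(C)(C)C | intermediate
22 | B-alkyl-9-BBN from hydroboration of the vinyl group of 17 (boron on the terminal carbon) | B1(CC[C@@]23O[C@@H](CC/C(C)=C\CO[Si](C)(C)C(C)(C)C)[C@@](C)(CC[C@@H]2O[Si](C)(C)C(C)(C)C)OC3=O)C4CCCC1CCC4 | intermediate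
23 | tris-TBS ether of the target, (1R,2S,5R,9S)-2-[(TBS)oxy]-9-(TBSO-pentenyl)-1-[(3Z)-5-[(TBS)oxy]-4-methylpent-3-en-1-yl]-5-methyl-6,8-dioxabicyclo[3.2.2]nonan-7-one | C/C(=C/CC[C@@]12O[C@@H](CC/C(C)=C\CO[Si](C)(C)C(C)(C)C)[C@@](C)(CC[C@@H]1O[Si](C)(C)C(C)(C)C)OC2=O)CO[Si](C)(C)C(C)(C)C | intermediate
24 | CNP0105745.1, (1R,2S,5R,9S)-2-hydroxy-9-[(3Z)-5-hydroxy-3-methylpent-3-en-1-yl]-1-[(3Z)-5-hydroxy-4-methylpent-3-en-1-yl]-5-methyl-6,8-dioxabicyclo[3.2.2]nonan-7-one | C/C(=C/CC[C@@]12O[C@@H](CC/C(C)=C\CO)[C@@](C)(CC[C@@H]1O)OC2=O)CO | target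

## Step count and risks

Total: 15 steps. Longest linear sequence: 13 steps (steps 1–11, 14, 15, from nerol).

**Step 11 (ylide formation / [1,2]-shift).** The ring oxygen can reach the carbenoid only from the minor chair with the side chain and ester oxygen axial, so C–H insertion or carbenoid dimerisation may win, and retention at C2 is not guaranteed. The fallback leaves 15 and returns at 17. The anomeric silyl acetal of 15 is cleaved selectively (TBAF/AcOH, THF, −40 °C) to lactol diazo ester F1, which NaBH4 opens to diol diazo ester F2. On this acyclic chain Rh2(OAc)4 effects an ordinary six-ring O–H insertion at the secondary hydroxyl to give dioxanone alcohol F3. Dess–Martin oxidation gives dioxanone aldehyde F4, and a chelated intramolecular aldol (TiCl4, i-Pr2NEt, −78 °C) closes the bridge to hydroxy lactone F5. Silylation (TBSOTf, 2,6-lutidine) gives 17.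

**Step 6 (MeLi addition / in situ acylation).** The facial selectivity at the tertiary centre or the one-pot acylation of the hindered alkoxide may be poor. The fallback leaves 9 and returns at 12. Compound 9 is hydrogenated first (H2, RhCl(PPh3)3) to saturated ketone F6. Dimethylsulfonium methylide then adds axially, anti to the axial anomeric silyloxy group, to give spiro-epoxide F7 with oxygen equatorial. LiEt3BH opens the epoxide at CH2 to tertiary alcohol F8, and diketene/DMAP gives 12.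

**Step 4 (kinetic resolution / Achmatowicz).** The yield is at most 50 % and the ee of the product depends on conversion. The fallback leaves 7 and returns at 8. Racemic 7 is oxidised (MnO2) to furyl ketone F9. Noyori transfer hydrogenation (RuCl[(S,S)-TsDPEN](p-cymene), HCO2H/Et3N; enantiomer chosen by analogy with aryl ketones) gives (S)-furyl carbinol F10. VO(acac)2/t-BuOOH Achmatowicz rearrangement then gives 8.

## Further compounds

F1 | step 11 | (2S,3R)-6-hydroxy-2-(TBSO-pentenyl)-3-methyloxan-3-yl 2-diazobut-3-enoate, anomer mixture | C[C@@]1(OC(=O)C(=[N+]=[N-])C=C)CCC(O)O[C@H]1CC/C(C)=C\CO[Si](C)(C)C(C)(C)C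
F2 | step 11 | (4R,5S,8Z)-10-[(TBS)oxy]-1,5-dihydroxy-4,8-dimethyldec-8-en-4-yl 2-diazobut-3-enoate | OCCC[C@@](C)(OC(=O)C(=[N+]=[N-])C=C)[C@@H](O)CC/C(C)=C\CO[Si](C)(C)C(C)(C)C
F3 | step 11 | (5S,6R)-3-ethenyl-6-(3-hydroxypropyl)-6-methyl-5-(TBSO-pentenyl)-1,4-dioxan-2-one, C3 epimers | OCCC[C@@]1(C)OC(=O)C(C=C)O[C@H]1CC/C(C)=C\CO[Si](C)(C)C(C)(C)C
F4 | step 11 | 3-[(2R,3S)-5-ethenyl-2-methyl-6-oxo-3-(TBSO-pentenyl)-1,4-dioxan-2-yl]propanal | O=CCC[C@@]1(C)OC(=O)C(C=C)O[C@H]1CC/C(C)=C\CO[Si](C)(C)C(C)(C)C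
F5 | step 11 | (1R,2S,5R,9S)-1-ethenyl-2-hydroxy-5-methyl-9-(TBSO-pentenyl)-6,8-dioxabicyclo[3.2.2]nonan-7-one | C=C[C@@]12O[C@@H](CC/C(C)=C\CO[Si](C)(C)C(C)(C)C)[C@@](C)(CC[C@@H]1O)OC2=O
F6 | step 6 | (2S,6S)-6-[(TBS)oxy]-2-(TBSO-pentenyl)oxan-3-one | O=C1CC[C@H](O[Si](C)(C)C(C)(C)C)O[C@H]1CC/C(C)=C\CO[Si](C)(C)C(C)(C)C
F7 | step 6 | spiro-epoxide of F6 at C3, 1,5-dioxaspiro[2.5]octane with epoxide oxygen trans to the TBSO-pentenyl chain | C1O[C@@]12CC[C@H](O[Si](C)(C)C(C)(C)C)O[C@H]2CC/C(C)=C\CO[Si](C)(C)C(C)(C)C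
F8 | step 6 | (2S,3R,6S)-6-[(TBS)oxy]-2-(TBSO-pentenyl)-3-methyloxan-3-ol | C[C@@]1(O)CC[C@H](O[Si](C)(C)C(C)(C)C)O[C@H]1CC/C(C)=C\CO[Si](C)(C)C(C)(C)C
F9 | step 4 | (4Z)-6-[(TBS)oxy]-1-(furan-2-yl)-4-methylhex-4-en-1-one | O=C(CC/C(C)=C\CO[Si](C)(C)C(C)(C)C)c1ccco1
F10 | step 4 | (1S,4Z)-6-[(TBS)oxy]-1-(furan-2-yl)-4-methylhex-4-en-1-ol | O[C@@H](CC/C(C)=C\CO[Si](C)(C)C(C)(C)C)c1ccco1
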